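Ring B of the 5',7'-dihydroxycoumarin unit (primed locants) carries three adjacent oxygens at C8a', C8' and C7', the same pattern as an aryl alkyl squarate. The hindered diaryl ether bond C8'–O is therefore made on a four-membered ring by addition–elimination, and ring B is grown around it. In one operation, a Stille coupling of a 4-chlorocyclobutenone with a 1-isopropoxyvinylstannane joins C5'–C6'; the vinylcyclobutenone then opens to a dienylketene and closes C4a'–C8a' to a phenol whose only free hydroxyl is at C8a'. The precursor is the racemic 4-chloro-3-isopropoxy-2-aryloxycyclobutenone made from squaric acid and 8-hydroxy-7-methoxycoumarin.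

Key step: step 7

Remark: Ar is 7-methoxy-2-oxo-2H-chromen-8-yl; the cyclobutenone carbons map as C1 (ketone) = C8a', C2 = C8', C3 = C7', C4 = C6'; isopropyl is kept on both ring B oxygens because BCl3 removes secondary alkyl ethers beside the C7 methyl ether, which an ethyl ether from the purchasable 1-ethoxyvinylstannane would not allow.

Step 1
Reactants: 1 squaric acid
Product: 2 3,4-dichlorocyclobut-3-ene-1,2-dione (squaryl dichloride)
Conditions: (COCl)2 (2.2 equiv), DMF (cat.), CH2Cl2, 40 °C
Reagents that add atoms: oxalyl chloride, O=C(Cl)C(=O)Cl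
Why: Vilsmeier-type activation (chloroiminium from DMF and oxalyl chloride) turns both vinylogous acid hydroxyls into vinylogous acid chlorides, the standard preparation of this dichloride.

Step 2
Reactants: 2 squaryl dichloride
Product: 3 3-chloro-4-isopropoxycyclobut-3-ene-1,2-dione
Conditions: i-PrOH (1.0 equiv), CH2Cl2, -20 to 20 °C, N2 sweep; distillation
Reagents that add atoms: propan-2-ol, CC(C)O
Why: Vinylogous acyl substitution (addition–elimination) by one equivalent of alcohol should stop at the ester chloride, because the first alkoxy group donates into the ring and deactivates the second chloride.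

Step 3
Reactants: 3 3-chloro-4-isopropoxycyclobut-3-ene-1,2-dione; 4 8-hydroxy-7-methoxycoumarin
Product: 5 3-isopropoxy-4-[(7-methoxy-2-oxo-2H-chromen-8-yl)oxy]cyclobut-3-ene-1,2-dione
Conditions: i-Pr2NEt (1.1 equiv), CH2Cl2, -40 to 0 °C
Reagents that add atoms: none
Why: Addition–elimination of the phenoxide at the chlorine-bearing sp2 carbon (vinylogous O-acylation) is insensitive to the two ortho substituents of the phenol, and chloride leaves far more readily than isopropoxide, so only the mixed aryl alkyl squarate should form.

Step 4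
Reactants: 5 mixed aryl isopropyl squarate
Product: 6 4-hydroxy-3-isopropoxy-2-[(7-methoxy-2-oxo-2H-chromen-8-yl)oxy]cyclobut-2-en-1-one (racemic)
Conditions: LiAlH(O-t-Bu)3 (1.05 equiv), THF, -78 °C; NaH2PO4/Na2HPO4 buffer (pH 7)
Reagents that add atoms: none
Why: Chemoselective 1,2-reduction of a squarate ester with a bulky hydride, known for dialkyl squarates, should go to the carbonyl conjugated with the poorly donating aryloxy group (the one next to the isopropoxy carbon) and keep the better stabilised vinylogous isopropyl ester ketone beside C8'; the new stereocentre is formed racemic and disappears in step 7.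

Step 5
Reactants: 6 4-hydroxycyclobutenone
Product: 8 4-chloro-3-isopropoxy-2-[(7-methoxy-2-oxo-2H-chromen-8-yl)oxy]cyclobut-2-en-1-one (racemic), via mesylate 7 (not isolated)
Conditions: MsCl, 2,4,6-collidine, LiCl, DMF, 0 °C; rapid non-aqueous filtration, used at once
Reagents that add atoms: lithium chloride, [Li+].[Cl-]; methanesulfonyl chloride, CS(=O)(=O)Cl (its chloride joins the same pool)
Why: Allylic chlorination of the Collington–Meyers type (buffered mesylation, then chloride displacement) avoids aqueous acid, and the conjugated 4-chloride is the stable allylic isomer whether substitution is direct or through an ion pair; the centre stays racemic.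

Step 6
Reactants: 9 isopropyl vinyl ether
Product: 11 tributyl(1-isopropoxyvinyl)stannane, via 1-isopropoxyvinyllithium 10 (not isolated)
Conditions: t-BuLi, THF, -78 to 0 °C; Bu3SnCl, -78 to 20 °C
Reagents that add atoms: tributyltin chloride, CCCC[Sn](Cl)(CCCC)CCCC
Why: Alpha-lithiation of an alkyl vinyl ether with tert-butyllithium followed by stannylation is the standard route to 1-alkoxyvinylstannanes.

Step 7
Reactants: 8 4-chlorocyclobutenone; 11 tributyl(1-isopropoxyvinyl)stannane
Product: 15 8-(2-hydroxy-4,6-diisopropoxyphenoxy)-7-methoxy-2H-chromen-2-one, via alkenylcyclobutenone 12 (not isolated), via dienylketene 13 (not isolated), via cyclohexadienone 14 (not isolated)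
Conditions: PdCl2(PhCN)2 (5 mol %), tri(2-furyl)phosphine (10 mol %), dioxane, 50 °C then 100 °C
Reagents that add atoms: none
Why: Stille coupling with in situ benzannulation: zerovalent palladium inserts into the allylic, alpha-keto C–Cl bond of 8, and transmetalation with 11 followed by reductive elimination joins C6' to C5' to give 12. On warming, 12 undergoes 4π-electrocyclic opening of the C8a'–C6' bond to dienylketene 13, which closes ring B by a thermal disrotatory 6π-electrocyclization between the ketene carbon C8a' and the methylene C4a' to give dienone 14, and enolisation gives phenol 15. The closest known reaction type is the palladium-catalysed coupling of 4-chlorocyclobutenones with alkenylstannanes that delivers phenols directly. No stereocentre is created, since the racemic sp3 carbon of 8 ends as the aromatic C6'–H. The step needs bond formation at the chlorine-bearing carbon and a ketene geometry with the vinyl group turned inward; the first follows from reductive elimination at the alpha-keto carbon to the conjugated enone, the second from the reversibility of ring opening, which lets an outward-rotated ketene re-close until the cyclisable isomer is drained to the arene. The oxygen pattern is fixed by the precursor: the ketone becomes the single free hydroxyl at C8a', next to C8'–OAr, with isopropyl ethers at C7' and C5'.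

Step 8
Reactants: 15 ring B phenol
Product: 16 2-hydroxy-4,6-diisopropoxy-3-[(7-methoxy-2-oxo-2H-chromen-8-yl)oxy]benzaldehyde
Conditions: MgCl2, Et3N, (CH2O)n, MeCN, reflux; dilute aqueous acid work-up
Reagents that add atoms: paraformaldehyde (formaldehyde unit), C=O
Why: Magnesium-mediated ortho-formylation (Casnati–Skattebøl type) delivers formaldehyde only ortho to the magnesium phenoxide, and C4a' is the single free ortho carbon of the one free phenol, so the equally activated C6' should stay untouched.

Step 9
Reactants: 16 salicylaldehyde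
Product: 19 5,7-diisopropoxy-8-[(7-methoxy-2-oxo-2H-chromen-8-yl)oxy]-2H-chromen-2-one, via E-cinnamate ester 17 (not isolated), via Z-cinnamate ester 18 (not isolated)
Conditions: Ph3P=CHCO2Et (1.5 equiv), N,N-diethylaniline, 210 °C
Reagents that add atoms: ethyl (triphenylphosphoranylidene)acetate, CCOC(=O)C=P(c1ccccc1)(c1ccccc1)c1ccccc1
Why: Wittig olefination with the stabilised ylide, thermal E-to-Z isomerisation and lactonisation onto the C8a' hydroxyl make up the classical one-pot coumarin synthesis from salicylaldehydes in hot N,N-diethylaniline.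

Step 10
Reactants: 19 diisopropyl ether of the target
Product: 20 5,7-dihydroxy-8-[(7-methoxy-2-oxo-2H-chromen-8-yl)oxy]-2H-chromen-2-one (CNP0305396.0)
Conditions: BCl3 (6 equiv), CH2Cl2, -78 to 0 °C; H2O quench
Reagents that add atoms: none
Why: Lewis acid dealkylation with BCl3 cleaves secondary alkyl aryl ethers at or below 0 °C, where the aryl methyl ether, the diaryl ether and both lactones should persist.

Compound list
1 | squaric acid | OC1=C(O)C(=O)C1=O | starting material
2 | 3,4-dichlorocyclobut-3-ene-1,2-dione | ClC1=C(Cl)C(=O)C1=O | intermediate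
3 | 3-chloro-4-isopropoxycyclobut-3-ene-1,2-dione | CC(C)OC1=C(Cl)C(=O)C1=O | intermediate
4 | 8-hydroxy-7-methoxy-2H-chromen-2-one | COc1ccc2ccc(=O)oc2c1O | starting material
5 | 3-isopropoxy-4-[(7-methoxy-2-oxo-2H-chromen-8-yl)oxy]cyclobut-3-ene-1,2-dione | COc1ccc2ccc(=O)oc2c1OC1=C(OC(C)C)C(=O)C1=O | intermediate
6 | 4-hydroxy-3-isopropoxy-2-[(7-methoxy-2-oxo-2H-chromen-8-yl)oxy]cyclobut-2-en-1-one (racemic) | COc1ccc2ccc(=O)oc2c1OC1=C(OC(C)C)C(O)C1=O | intermediate
7 | 2-isopropoxy-3-[(7-methoxy-2-oxo-2H-chromen-8-yl)oxy]-4-oxocyclobut-2-en-1-yl methanesulfonate (racemic) | COc1ccc2ccc(=O)oc2c1OC1=C(OC(C)C)C(OS(C)(=O)=O)C1=O | intermediate (not isolated)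
8 | 4-chloro-3-isopropoxy-2-[(7-methoxy-2-oxo-2H-chromen-8-yl)oxy]cyclobut-2-en-1-one (racemic) | COc1ccc2ccc(=O)oc2c1OC1=C(OC(C)C)C(Cl)C1=O | intermediate
9 | isopropyl vinyl ether | C=COC(C)C | starting material
10 | 1-isopropoxyvinyllithium | [Li]C(=C)OC(C)C | intermediate (not isolated)
11 | tributyl(1-isopropoxyvinyl)stannane | CCCC[Sn](CCCC)(CCCC)C(=C)OC(C)C | intermediate
12 | 3-isopropoxy-4-(1-isopropoxyvinyl)-2-[(7-methoxy-2-oxo-2H-chromen-8-yl)oxy]cyclobut-2-en-1-one (racemic) | COc1ccc2ccc(=O)oc2c1OC1=C(OC(C)C)C(C(=C)OC(C)C)C1=O | intermediate (not isolated)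
13 | (3E)-3,5-diisopropoxy-2-[(7-methoxy-2-oxo-2H-chromen-8-yl)oxy]hexa-1,3,5-trien-1-one (C2 and C5 cis) | COc1ccc2ccc(=O)oc2c1OC(=C=O)/C(OC(C)C)=C\C(=C)OC(C)C | intermediate (not isolated)
14 | 3,5-diisopropoxy-2-[(7-methoxy-2-oxo-2H-chromen-8-yl)oxy]cyclohexa-2,4-dien-1-one | COc1ccc2ccc(=O)oc2c1OC1=C(OC(C)C)C=C(OC(C)C)CC1=O | intermediate (not isolated)
15 | 8-(2-hydroxy-4,6-diisopropoxyphenoxy)-7-methoxy-2H-chromen-2-one | COc1ccc2ccc(=O)oc2c1Oc1c(O)cc(OC(C)C)cc1OC(C)C | intermediate
16 | 2-hydroxy-4,6-diisopropoxy-3-[(7-methoxy-2-oxo-2H-chromen-8-yl)oxy]benzaldehyde | COc1ccc2ccc(=O)oc2c1Oc1c(O)c(C=O)c(OC(C)C)cc1OC(C)C | intermediate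
17 | ethyl (E)-3-{2-hydroxy-4,6-diisopropoxy-3-[(7-methoxy-2-oxo-2H-chromen-8-yl)oxy]phenyl}acrylate | CCOC(=O)/C=C/c1c(O)c(Oc2c(OC)ccc3ccc(=O)oc23)c(OC(C)C)cc1OC(C)C | intermediate (not isolated)
18 | ethyl (Z)-3-{2-hydroxy-4,6-diisopropoxy-3-[(7-methoxy-2-oxo-2H-chromen-8-yl)oxy]phenyl}acrylate | CCOC(=O)/C=C\c1c(O)c(Oc2c(OC)ccc3ccc(=O)oc23)c(OC(C)C)cc1OC(C)C | intermediate (not isolated)
19 | 5,7-diisopropoxy-8-[(7-methoxy-2-oxo-2H-chromen-8-yl)oxy]-2H-chromen-2-one | COc1ccc2ccc(=O)oc2c1Oc1c(OC(C)C)cc(OC(C)C)c2ccc(=O)oc12 | intermediate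
20 | 5,7-dihydroxy-8-[(7-methoxy-2-oxo-2H-chromen-8-yl)oxy]-2H-chromen-2-one | COc1ccc2ccc(=O)oc2c1Oc1c(O)cc(O)c2ccc(=O)oc12 | target

Total step count: 10. Longest linear sequence: 9 steps (steps 1 to 5, then 7 to 10); step 6 is a one-step side branch.

Steps most likely to fail

Step 7. The chloride may ionise or hydrolyse, or the enol ether stannane may lose tin to adventitious acid, before oxidative addition and transmetalation occur; the ketene may also be consumed intermolecularly before it reaches the cyclisable geometry. The fallback gives up the ring construction and forms C8'–O directly by copper-catalysed Ullmann coupling on a preformed coumarin. It sets out from 4. Purchased 5,7-dihydroxycoumarin (Oc1cc(O)c2ccc(=O)oc2c1) would be alkylated with 2-bromopropane and K2CO3 in DMF to 5,7-diisopropoxy-2H-chromen-2-one F1. Iodination with N-iodosuccinimide and catalytic CF3CO2H in MeCN is expected mainly at C8 and should give 8-iodo-5,7-diisopropoxy-2H-chromen-2-one F2, the 6-iodo isomer being removed by chromatography. Coupling of F2 with 4 (CuI, picolinic acid, K3PO4, DMSO, 90 to 110 °C) would give 19 directly, where the route is rejoined; steps 8 and 9 are then not needed. Both partners are flanked on two sides, so this coupling is expected to be slow, which is why it is the reserve and not the main route.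

Step 4. The hydride may be delivered to the carbonyl next to the aryloxy carbon, which would place the retained ketone on the wrong side. The fallback inverts the site by masking instead of reducing the carbonyl that the reagent prefers. It sets out from 5. Ketalisation with MeOSiMe3 and catalytic Me3SiOTf in CH2Cl2 at -78 °C (Noyori conditions), which follows the same electrophilicity preference, would give 2-isopropoxy-4,4-dimethoxy-3-[(7-methoxy-2-oxo-2H-chromen-8-yl)oxy]cyclobut-2-en-1-one F3. Reduction of the remaining ketone with i-Bu2AlH in CH2Cl2 at -78 °C would give 2-isopropoxy-4,4-dimethoxy-3-[(7-methoxy-2-oxo-2H-chromen-8-yl)oxy]cyclobut-2-en-1-ol F4 (racemic). Mild ketal hydrolysis (oxalic acid on moist silica gel, CH2Cl2) then returns the route at 6.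

Step 5. Activation of the hydroxyl may lead to ionisation and capture by water with loss of the aryloxy group, or the chloride may decompose during isolation. The fallback never makes a chloride and uses an allylic ester as the electrophile. It sets out from 6. Acetylation (Ac2O, pyridine, 0 °C) would give 2-isopropoxy-3-[(7-methoxy-2-oxo-2H-chromen-8-yl)oxy]-4-oxocyclobut-2-en-1-yl acetate F5 (racemic). Stille coupling of this allylic acetate with 11 (Pd(dba)2, LiCl, DMF, 25 to 60 °C, then 100 °C) should pass through 12 and return the route at 15.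

Further compounds
F1 | step 7 | 5,7-diisopropoxy-2H-chromen-2-one | CC(C)Oc1cc(OC(C)C)c2ccc(=O)oc2c1
F2 | step 7 | 8-iodo-5,7-diisopropoxy-2H-chromen-2-one | CC(C)Oc1cc(OC(C)C)c2ccc(=O)oc2c1I
F3 | step 4 | 2-isopropoxy-4,4-dimethoxy-3-[(7-methoxy-2-oxo-2H-chromen-8-yl)oxy]cyclobut-2-en-1-one | COc1ccc2ccc(=O)oc2c1OC1=C(OC(C)C)C(=O)C1(OC)OC
F4 | step 4 | 2-isopropoxy-4,4-dimethoxy-3-[(7-methoxy-2-oxo-2H-chromen-8-yl)oxy]cyclobut-2-en-1-ol (racemic) | COc1ccc2ccc(=O)oc2c1OC1=C(OC(C)C)C(O)C1(OC)OC
F5 | step 5 | 2-isopropoxy-3-[(7-methoxy-2-oxo-2H-chromen-8-yl)oxy]-4-oxocyclobut-2-en-1-yl acetate (racemic) | COc1ccc2ccc(=O)oc2c1OC1=C(OC(C)C)C(OC(C)=O)C1=O
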